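## The problem

The target 30 consists of two trans-2,3-diaryl-2,3-dihydrobenzofurans joined by a single bond from C3 of unit 1 to C5 of unit 2. Unit 1 is fused to ring A, which carries the (Z)-4-hydroxystyryl group at C4, right beside the crowded C3, and a hydroxyl at C6; unit 2 is fused to ring M, which carries a hydroxyl at C7, and has a 3,5-dihydroxyphenyl ring on C3. There are four stereocentres in two trans pairs of opposite absolute sense: (2S,3S) in unit 1 and (2R,3R) in unit 2. Within a pair C3 can control C2, because the C2–O1 bond is a para-oxygenated benzylic ether that ionises in acid and recloses to the more stable trans ring. Between the pairs there is no useful relay, since the nearest centre of unit 2 lies four bonds from C3 of unit 1, so each pair needs its own source of absolute configuration. The fragile parts are the cis-stilbene (acid, light and palladium hydrides isomerise it, and acid cyclises it onto electron-rich rings), the seven phenols once free (oxidation), the two benzylic C2–O1 bonds (Lewis acids) and the doubly benzylic C3–H bonds (strong base opens the ring by loss of phenoxide). The feature that invites the key step is C2 of unit 1: a lone sp3 carbon with one aryl group, bonded to C3 on one side and O1 on the other, where O1–C7a–C3a–C3 is the four-atom backbone of an ortho-quinone methide of ring A. C2 can therefore be delivered as a one-carbon ylide, and because the same C3 carries unit 2, the methide precursor is reached by adding a unit 2 aryl metal to a ring A salicylaldehyde.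

## Retrosynthesis

**Stilbene last (bond from C4 of ring A to the styryl carbon).** The cis-alkene is the most fragile part of 30 and is made in the penultimate step. Cutting between C4 of ring A and the styryl carbon leads through heptaacetate 29 and diarylalkyne 28 to aryl bromide 26 and 4-ethynylphenyl acetate 27. Compared with a Wittig reaction across the C=C bond, this cut needs no aldehyde at the crowded C4 position, and the Z geometry comes from syn addition of hydrogen. Compared with coupling a (Z)-styryl metal, it uses a partner that can be bought. The forward steps must couple next to the substituted C3a position, stop the hydrogenation at the alkene, and cleave seven esters under conditions mild enough for a cis-stilbene polyphenol.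

**Change of phenol protection (six O–CH3 bonds).** Bromide 26 is the hexaacetate of hexaphenol 25, which comes from hexamethyl ether 24. Methyl ethers are the one phenol protection that passes the aryl metal, carbene and acid steps that build the core, but their removal needs BBr3, which a cis-stilbene would not survive. Acetates tolerate palladium and hydrogen and come off with methanol. Making the exchange at the bromide stage, before any alkyne or alkene exists, reconciles the two at the cost of two steps.

**Unit 1 by [4+1] (C2–C3 and C2–O1).** Removing C2 of unit 1 with its 4-methoxyphenyl group from 24 leaves ortho-quinone methide 22 and a one-carbon donor, benzylide 23; their storable forms are sulfone 17 and sulfonium salt 21. The neighbouring cuts are weaker here. The carbene C–H insertion used for unit 2 would need a hydrazone and a diazo group on a benzophenone carbon flanked by bromine and an alkoxy group on ring A. An oxidative phenol–stilbene coupling would be neither regioselective nor compatible with the electron-rich unit 2. The [4+1] cut removes one ring, two bonds and two stereocentres, leaves all of 24 except one benzylic carbon in 17, and lets the chirality of unit 1 come from a small reagent. It requires that the ylide add to the methide carbon faster than its salt benzylates oxygen nucleophiles, that closure give the trans ring, and that the sulfide fix the absolute sense.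

**Methide precursor (bond between the future C3 of unit 1 and C5 of ring M).** Sulfone 17 is the sulfinic acid exchange product of ortho-hydroxybenzhydrol 16. Carbinol 16 is cut between the carbinol carbon and C5 of ring M into aryl bromide 11 (used as arylmagnesium bromide 14) and salicylaldehyde 13 (used as phenoxide 15). The opposite polarity would need a formyl group on unit 2 and a metal between bromine and oxygen on ring A. The bond forms before any stereocentre of unit 1 exists, so the carbinol and sulfonyl carbons may be epimer mixtures. The forward reaction must spare the ring A bromide, which an arylmagnesium halide does.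

**Unit 2 (C2–C3 of unit 2).** trans-Bromide 11 is the C2 epimer of cis-bromide 10, which is opened at C2–C3 to diaryldiazomethane 9 and, behind it, hydrazone 8, ketone 7 and carbinol 6. Carbinol 6 is cut into aldehyde 3 and arylmagnesium bromide 5 (from bromide 4), and 3 is the 4-methoxybenzyl ether of phenol 1, made with bromide 2. Asymmetric C–H insertion is preferred here over a second [4+1] because unit 2 is the first stereogenic piece: its enantiomeric purity cannot be repaired later by separating diastereomers, so the ligand-controlled method is used here, while unit 1 can rely on unit 2 already being a single enantiomer. Ring M, with bromine at C5 and oxygen at C7, is bought ready-made as 1. The sequence must set C3 absolutely; C2 follows by acid equilibration.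

**Ring A aldehyde.** Aldehyde 13 comes from 12 by removal of the methyl group ortho to the formyl group, and 12 from bromide 4 by formylation. Bromide 4 thus supplies both ring A and the resorcinol ring of unit 2.

**Sulfonium salt.** Salt 21 is cut at sulfur into bromide 2 and thiolane 20, and 20 at both C–S bonds into dimesylate 19 and diol 18. Because 20 is C2-symmetric, alkylation creates no stereocentre at sulfur.

## Roads not taken

**Alternative 1:** The cut is the C3–C3a bond of unit 2, made by ring contraction of the flavanone (2R)-6-chloro-8-methoxy-2-(4-methoxyphenyl)chroman-4-one A1. In the forward step PhI(OAc)2, HC(OMe)3 and H2SO4 in methanol form the enol ether, iodinate C3 and trigger a 1,2-shift of the ring M carbon from the carbonyl carbon to C3, giving methyl (2R,3R)-5-chloro-7-methoxy-2-(4-methoxyphenyl)-2,3-dihydro-1-benzofuran-3-carboxylate A2.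
- Merits: flavanones are easy to make; the contraction is a known reaction of this class; one stereocentre (C2) governs the outcome and the trans ester is the thermodynamic product.
- Weak points: A2 carries an ester at C3 where the target has the resorcinol ring, so that ring must be built from the ester or introduced by a decarboxylative arylation that passes through a planar C3. The C2 centre of A1 can racemise by retro-oxa-Michael opening in strong acid. The oxidant meets electron-rich anisole rings. An aryl chloride is a poorer handle than a bromide for the later metalation. Unit 1 is left unsolved.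
- Comparison: this road is at least as simple in stereochemical logic for unit 2, since one centre controls the other by equilibration. The chosen plan offers in return a unit 2 (11) that arrives in six steps with its C3 aryl ring in place and without an oxidant, and a key step that addresses the harder half, unit 1.

**Alternative 2:** The cut goes through ring M itself (C3a–C7a and C6–C7) together with the dihydrofuran of unit 2. The precursor is the furyl ynol ether 4-bromo-2-[(1S,2R)-1-(3,5-dimethoxyphenyl)-2-(ethynyloxy)-2-(4-methoxyphenyl)ethyl]furan A3. The cationic gold complex Ph3PAuNTf2 activates the alkyne, furan C2 attacks the oxygen-bearing alkyne carbon, and the furan opens and recloses to the phenol (2R,3R)-5-bromo-3-(3,5-dimethoxyphenyl)-2-(4-methoxyphenyl)-2,3-dihydro-1-benzofuran-7-ol A4.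
- Merits: two rings form in one atom-economic isomerisation; the C7 hydroxyl emerges free and distinct from the other oxygens; both stereocentres are fixed in an open-chain precursor and no epimerisation step is needed.
- Weak points: A3 needs both centres set in an acyclic furyl diaryl ethanol first. The ynol ether of a 4-methoxybenzylic secondary alcohol is prone to ionisation and to sigmatropic rearrangement. A 4-bromofuran must be carried. The sequence builds an arene that can be bought. Unit 1 still has to be annulated.
- Comparison: this road is better in atom economy and in differentiating the C7 oxygen. The differentiation is not needed here, because all phenols are unmasked together, and the chosen plan takes ring M with the correct substituents from aldehyde 1.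

**Alternative 3:** The cut is O1–C7a and C3–C3a of unit 1, the [3+2] complement of the chosen [4+1]. Ring A arrives as the aryne 3-bromo-5-methoxybenzyne A6, released by CsF, and inserts into the C–O bond of the enantiopure epoxide 4-{(2R,3R)-3-[(2R,3R)-3-(3,5-dimethoxyphenyl)-7-methoxy-2-(4-methoxyphenyl)-2,3-dihydro-1-benzofuran-5-yl]oxiran-2-yl}phenyl 4-methylbenzenesulfonate A5. The epoxide oxygen attacks the aryne carbon remote from bromine, the epoxide opens at the carbon bearing unit 2, and the aryl anion closes onto it to give 4-{(2S,3S)-4-bromo-3-[(2R,3R)-3-(3,5-dimethoxyphenyl)-7-methoxy-2-(4-methoxyphenyl)-2,3-dihydro-1-benzofuran-5-yl]-6-methoxy-2,3-dihydro-1-benzofuran-2-yl}phenyl 4-methylbenzenesulfonate A7.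
- Merits: it is the most convergent of the plans; C2 is imported with a configuration fixed by an asymmetric epoxidation; bromine steers the regiochemistry of aryne attack.
- Weak points: C3 passes through a benzylic cation, so its configuration is not transferred from A5 and the trans ring depends on the closure. The aryl anion sits next to bromine and can expel it to a second aryne. An epoxide oxygen is a weak aryne trap, and an electron-rich stilbene oxide rearranges easily to a diarylacetaldehyde. The tosylate that biases the ring opening is a seventh protecting group with its own basic removal.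
- Comparison: this road is better in convergence and in the origin of C2. The chosen plan offers in return bond formation by addition and SN2 closure without a free cation at C3, bromine as a pure spectator, mild carbonate base as the only reagent, and a uniform set of methyl ethers.

Key step: step 14

Assumption on step 14: ylide 23 is taken to react through the conformer and open face that benzylides of this thiolane use in aldehyde epoxidation; on that model the (2S,5S)-sulfide gives (2S)-configured C2, so the salt is made from (2R,5R)-hexane-2,5-diol.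

Assumption on step 5: Rh2(R-PTAD)4 is taken to be the antipode that gives the (3R) centre of 10; if the sense is opposite, Rh2(S-PTAD)4 is used and nothing else changes.

## Route

Step 1
Reactants: 1 5-bromo-2-hydroxy-3-methoxybenzaldehyde; 2 4-methoxybenzyl bromide
Product: 3 5-bromo-3-methoxy-2-[(4-methoxyphenyl)methoxy]benzaldehyde
Conditions: K2CO3, DMF, rt
Reagents that add atoms: none
Why: Williamson ether synthesis; the phenoxide of 1, acidified by the ortho formyl group, should be alkylated cleanly by the benzylic bromide, which places the future C2 of unit 2 on oxygen.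

Step 2
Reactants: 4 1-bromo-3,5-dimethoxybenzene; 3 5-bromo-3-methoxy-2-[(4-methoxyphenyl)methoxy]benzaldehyde
Product: 6 {5-bromo-3-methoxy-2-[(4-methoxyphenyl)methoxy]phenyl}(3,5-dimethoxyphenyl)methanol (racemic), via 3,5-dimethoxyphenylmagnesium bromide 5 (not isolated)
Conditions: 4, Mg, THF, reflux; then 3, THF, 0 °C to rt; aq. NH4Cl
Reagents that add atoms: none
Why: Grignard addition to an aldehyde; the aryl bromide of 3 does not exchange with an arylmagnesium halide at this temperature, and the new carbinol centre is removed by oxidation in step 3.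

Step 3
Reactants: 6 {5-bromo-3-methoxy-2-[(4-methoxyphenyl)methoxy]phenyl}(3,5-dimethoxyphenyl)methanol
Product: 7 {5-bromo-3-methoxy-2-[(4-methoxyphenyl)methoxy]phenyl}(3,5-dimethoxyphenyl)methanone
Conditions: DMP (triacetoxyperiodinane), CH2Cl2, rt
Reagents that add atoms: none
Why: Periodinane oxidation of a benzhydrol to the benzophenone under neutral conditions that should leave the 4-methoxybenzyl ether and the electron-rich rings untouched.

Step 4
Reactants: 7 {5-bromo-3-methoxy-2-[(4-methoxyphenyl)methoxy]phenyl}(3,5-dimethoxyphenyl)methanone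
Product: 8 hydrazone of 7, [{5-bromo-3-methoxy-2-[(4-methoxyphenyl)methoxy]phenyl}(3,5-dimethoxyphenyl)methylidene]hydrazine (E/Z mixture)
Conditions: N2H4·H2O, AcOH (cat.), EtOH, 80 °C
Reagents that add atoms: hydrazine, NN
Why: Condensation of a diaryl ketone with hydrazine gives the N-unsubstituted hydrazone; both geometric isomers lead to the same diazo compound.

Step 5
Reactants: 8 hydrazone of 7
Product: 10 (2S,3R)-5-bromo-3-(3,5-dimethoxyphenyl)-7-methoxy-2-(4-methoxyphenyl)-2,3-dihydro-1-benzofuran (cis), via diaryldiazomethane 9 (not isolated)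
Conditions: MnO2, CH2Cl2, 0 °C; filtration; Rh2(R-PTAD)4 (dirhodium tetrakis[(R)-N-phthaloyl-1-adamantylglycinate], 1 mol %), MeCN/CH2Cl2, 0 °C to rt
Reagents that add atoms: none
Why: Dehydrogenation of the hydrazone gives the donor/donor diazo compound 9, whose dirhodium carbene undergoes intramolecular 1,5 C–H insertion into the oxygen-activated benzylic C–H bond; the concerted insertion should give the cis ring, and the chiral carboxylate ligands set C3 (and with it C2) in absolute terms.

Step 6
Reactants: 10 (2S,3R)-5-bromo-3-(3,5-dimethoxyphenyl)-7-methoxy-2-(4-methoxyphenyl)-2,3-dihydro-1-benzofuran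
Product: 11 (2R,3R)-5-bromo-3-(3,5-dimethoxyphenyl)-7-methoxy-2-(4-methoxyphenyl)-2,3-dihydro-1-benzofuran (trans)
Conditions: TFA, CH2Cl2, 0 °C to rt
Reagents that add atoms: none
Why: Acid-mediated epimerisation; TFA reversibly ionises the C2–O1 bond to a 4-methoxybenzylic cation and reclosure should give the thermodynamically preferred trans ring by inversion at C2, while C3, which is not involved, keeps the configuration set in step 5.

Step 7
Reactants: 4 1-bromo-3,5-dimethoxybenzene
Product: 12 2-bromo-4,6-dimethoxybenzaldehyde
Conditions: POCl3, DMF, 0 to 90 °C; then ice-water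
Reagents that add atoms: N,N-dimethylformamide, CN(C)C=O; water, O
Why: Vilsmeier–Haack formylation; attack para to one methoxy group and ortho to the other (two equivalent sites next to bromine) is expected to prevail over the site flanked by both methoxy groups.

Step 8
Reactants: 12 2-bromo-4,6-dimethoxybenzaldehyde
Product: 13 2-bromo-6-hydroxy-4-methoxybenzaldehyde
Conditions: BCl3 (1.2 equiv), CH2Cl2, −78 to 0 °C; then H2O
Reagents that add atoms: none
Why: Chelation-controlled ether cleavage; BCl3 bound to the formyl oxygen removes only the methyl group of the ortho methoxy group through a six-membered boron chelate and leaves the para methoxy group and the bromide.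

Step 9
Reactants: 11 (2R,3R)-5-bromo-3-(3,5-dimethoxyphenyl)-7-methoxy-2-(4-methoxyphenyl)-2,3-dihydro-1-benzofuran; 13 2-bromo-6-hydroxy-4-methoxybenzaldehyde
Product: 16 3-bromo-2-{[(2R,3R)-3-(3,5-dimethoxyphenyl)-7-methoxy-2-(4-methoxyphenyl)-2,3-dihydro-1-benzofuran-5-yl](hydroxy)methyl}-5-methoxyphenol (both epimers at the carbinol carbon), via arylmagnesium bromide 14 (not isolated), via sodium phenoxide 15 (not isolated)
Conditions: 11, Mg, LiCl, THF, rt; separately 13, NaH (1.0 equiv), THF, 0 °C; phenoxide solution added to the Grignard solution, 0 °C to rt; aq. NH4Cl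
Reagents that add atoms: none
Why: Grignard addition to a salicylaldehyde whose phenol is masked as its sodium salt so that none of 14 is lost to protonation; magnesium chelation between phenoxide and formyl oxygen activates the aldehyde, an arylmagnesium halide does not exchange with the ring A bromide, and the carbinol centre is erased at the methide stage.

Step 10
Reactants: 16 the ortho-hydroxybenzhydrol of step 9
Product: 17 3-bromo-2-{[(2R,3R)-3-(3,5-dimethoxyphenyl)-7-methoxy-2-(4-methoxyphenyl)-2,3-dihydro-1-benzofuran-5-yl](4-methylbenzenesulfonyl)methyl}-5-methoxyphenol (both epimers at the sulfonyl carbon)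
Conditions: p-TolSO2H (excess, freshly liberated from its sodium salt), CH2Cl2, rt
Reagents that add atoms: p-toluenesulfinic acid, Cc1ccc(cc1)S(=O)O
Why: Acid-promoted substitution of an ortho-hydroxybenzhydrol; the sulfinic acid ionises the carbinol to the protonated methide and the soft sulfur nucleophile, present in excess, should capture it as the bench-stable sulfone.

Step 11
Reactants: 18 (2R,5R)-hexane-2,5-diol
Product: 19 (2R,5R)-hexane-2,5-diyl dimethanesulfonate
Conditions: MsCl, Et3N, CH2Cl2, 0 °C
Reagents that add atoms: methanesulfonyl chloride, CS(=O)(=O)Cl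
Why: Sulfonylation at oxygen activates both secondary alcohols without touching the stereocentres.

Step 12
Reactants: 19 (2R,5R)-hexane-2,5-diyl dimethanesulfonate
Product: 20 (2S,5S)-2,5-dimethylthiolane
Conditions: Na2S·9H2O, EtOH/H2O, rt
Reagents that add atoms: sodium sulfide, [Na+].[Na+].[S-2]
Why: Double SN2 displacement by sulfide, the second as a 5-exo-tet closure, inverts both carbons and gives the C2-symmetric (2S,5S)-thiolane.

Step 13
Reactants: 20 (2S,5S)-2,5-dimethylthiolane; 2 4-methoxybenzyl bromide
Product: 21 (2S,5S)-1-[(4-methoxyphenyl)methyl]-2,5-dimethylthiolan-1-ium tetrafluoroborate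
Conditions: NaBF4, acetone, rt
Reagents that add atoms: sodium tetrafluoroborate, [Na+].F[B-](F)(F)F
Why: S-Alkylation of a dialkyl sulfide by a benzylic bromide with anion metathesis driven by precipitation of NaBr; the two lone pairs of the C2-symmetric sulfide are equivalent, so a single salt should form.

Step 14
Reactants: 17 the sulfone of step 10; 21 (2S,5S)-1-[(4-methoxyphenyl)methyl]-2,5-dimethylthiolan-1-ium tetrafluoroborate
Product: 24 (2S,3S)-4-bromo-3-[(2R,3R)-3-(3,5-dimethoxyphenyl)-7-methoxy-2-(4-methoxyphenyl)-2,3-dihydro-1-benzofuran-5-yl]-6-methoxy-2-(4-methoxyphenyl)-2,3-dihydro-1-benzofuran, via ortho-quinone methide 22 (not isolated), via sulfonium ylide 23 (not isolated)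
Conditions: 21 (2 equiv), Cs2CO3 (3 equiv), CH2Cl2/MeCN, −20 °C to rt
Reagents that add atoms: none
Why: Cs2CO3 deprotonates the phenol of 17, loss of sulfinate releases ortho-quinone methide 22, and the same base converts salt 21 into the semi-stabilised benzylide 23. The ylide carbon adds to the exocyclic methide carbon (the future C3), restoring the aromaticity of ring A, and the phenoxide of the resulting betaine displaces the thiolane at the benzylic carbon with inversion in a 5-exo-tet closure, so that C2–C3 and C2–O1 form and the dihydrofuran ring of unit 1 is closed. The closest known reaction type is the formal [4+1] annulation of sulfonium ylides with ortho-quinone methides released from 2-(1-sulfonylalkyl)phenols, which gives trans-2,3-dihydrobenzofurans, combined with a C2-symmetric thiolanium benzylide as used in asymmetric ylide epoxidation. C2 is controlled by the sulfide: the methyl group cis to the benzylidene unit screens one face of the ylide carbon, and the SN2 closure passes that configuration on with inversion. C3 is controlled relative to C2: only the betaine that can place the unit 2 aryl group and the 4-methoxyphenyl group anti in the closing conformer cyclises readily, while the other can revert, so the trans (2S,3S) pair is expected. The centres of unit 2 lie four bonds from C3 and should not override the reagent, and because unit 2 is a single enantiomer any (2R,3R) product is a diastereomer that chromatography removes. The step needs C-alkylation of the methide by the ylide to outrun benzyl transfer from 21 to phenoxide or sulfinate; slow release of 22 by the heterogeneous base, an excess of 21 and the soft aryl-substituted methide carbon should secure this. No acid or oxidant is present, so the methyl ethers, the C4 bromide and unit 2 are spectators.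

Step 15
Reactants: 24 the hexamethyl ether of step 14
Product: 25 5-[(2R,3R)-5-[(2S,3S)-4-bromo-6-hydroxy-2-(4-hydroxyphenyl)-2,3-dihydro-1-benzofuran-3-yl]-7-hydroxy-2-(4-hydroxyphenyl)-2,3-dihydro-1-benzofuran-3-yl]benzene-1,3-diol
Conditions: BBr3 (excess), CH2Cl2, −78 °C to rt; then H2O
Reagents that add atoms: none
Why: Lewis acid cleavage of aryl methyl ethers; any reversible opening of the two benzylic C2–O1 bonds should reclose to the trans rings, which are the thermodynamic isomers, and no alkene is yet present that could cyclise.

Step 16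
Reactants: 25 the hexaphenol of step 15
Product: 26 hexaacetate of 25 (all six phenols acetylated; (2S,3S) in unit 1 and (2R,3R) in unit 2)
Conditions: Ac2O, pyridine, DMAP (cat.), rt
Reagents that add atoms: acetic anhydride, CC(=O)OC(C)=O
Why: DMAP-catalysed acetylation caps the six phenols as esters that survive palladium catalysis and hydrogenation, protect the rings from oxidation and make the aryl bromide less electron-rich.

Step 17
Reactants: 26 hexaacetate bromide; 27 4-ethynylphenyl acetate
Product: 28 heptaacetate diarylalkyne (26 with bromine replaced by a 2-(4-acetoxyphenyl)ethynyl group at C4 of ring A)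
Conditions: Pd(PPh3)2Cl2 (5 mol %), CuI (10 mol %), Et3N, DMF, 70 °C
Reagents that add atoms: none
Why: Sonogashira coupling of an aryl bromide with a terminal arylacetylene; the bromide is meta to both ring A oxygens and so not deactivated by resonance, and the tertiary amine should not cleave aryl acetates.

Step 18
Reactants: 28 heptaacetate diarylalkyne
Product: 29 heptaacetate (Z)-stilbene (the heptaacetate of 30)
Conditions: H2 (1 atm), Pd/CaCO3 poisoned with Pb(OAc)2, quinoline, EtOAc, rt
Reagents that add atoms: none
Why: Semi-hydrogenation of a diarylalkyne on lead-poisoned palladium adds hydrogen syn and should stop at the (Z)-alkene, quinoline suppressing over-reduction and Z-to-E isomerisation.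

Step 19
Reactants: 29 heptaacetate (Z)-stilbene
Product: 30 5-[(2R,3R)-7-hydroxy-5-{(2S,3S)-6-hydroxy-2-(4-hydroxyphenyl)-4-[(Z)-2-(4-hydroxyphenyl)ethenyl]-2,3-dihydro-1-benzofuran-3-yl}-2-(4-hydroxyphenyl)-2,3-dihydro-1-benzofuran-3-yl]benzene-1,3-diol (CNP0172909.2)
Conditions: NaOMe (cat.), degassed MeOH, 0 °C to rt, argon; then acidic ion-exchange resin
Reagents that add atoms: none
Why: Base-catalysed transesterification of aryl acetates by methanol runs near 0 °C, well below conditions that isomerise a cis-stilbene or open the dihydrofurans, and exclusion of oxygen protects the phenoxides.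

## Compound list

1 | 5-bromo-2-hydroxy-3-methoxybenzaldehyde | COc1cc(Br)cc(C=O)c1O | starting material
2 | 4-methoxybenzyl bromide | COc1ccc(CBr)cc1 | starting material
3 | 5-bromo-3-methoxy-2-[(4-methoxyphenyl)methoxy]benzaldehyde | COc1cc(Br)cc(C=O)c1OCc1ccc(OC)cc1 | intermediate
4 | 1-bromo-3,5-dimethoxybenzene | COc1cc(Br)cc(OC)c1 | starting material
5 | 3,5-dimethoxyphenylmagnesium bromide | COc1cc([Mg]Br)cc(OC)c1 | intermediate (not isolated)
6 | {5-bromo-3-methoxy-2-[(4-methoxyphenyl)methoxy]phenyl}(3,5-dimethoxyphenyl)methanol (racemic) | COc1cc(Br)cc(C(O)c2cc(OC)cc(OC)c2)c1OCc1ccc(OC)cc1 | intermediate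
7 | {5-bromo-3-methoxy-2-[(4-methoxyphenyl)methoxy]phenyl}(3,5-dimethoxyphenyl)methanone | COc1cc(Br)cc(C(=O)c2cc(OC)cc(OC)c2)c1OCc1ccc(OC)cc1 | intermediate
8 | hydrazone of 7 (E/Z mixture) | COc1cc(Br)cc(C(=NN)c2cc(OC)cc(OC)c2)c1OCc1ccc(OC)cc1 | intermediate
9 | 5-bromo-1-[diazo(3,5-dimethoxyphenyl)methyl]-3-methoxy-2-[(4-methoxyphenyl)methoxy]benzene | COc1cc(Br)cc(C(=[N+]=[N-])c2cc(OC)cc(OC)c2)c1OCc1ccc(OC)cc1 | intermediate (not isolated)
10 | (2S,3R)-5-bromo-3-(3,5-dimethoxyphenyl)-7-methoxy-2-(4-methoxyphenyl)-2,3-dihydro-1-benzofuran (cis) | Brc1cc(OC)c2c(c1)[C@@H](c1cc(OC)cc(OC)c1)[C@@H](c1ccc(OC)cc1)O2 | intermediate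
11 | (2R,3R)-5-bromo-3-(3,5-dimethoxyphenyl)-7-methoxy-2-(4-methoxyphenyl)-2,3-dihydro-1-benzofuran (trans) | Brc1cc(OC)c2c(c1)[C@@H](c1cc(OC)cc(OC)c1)[C@H](c1ccc(OC)cc1)O2 | intermediate
12 | 2-bromo-4,6-dimethoxybenzaldehyde | COc1cc(Br)c(C=O)c(OC)c1 | intermediate
13 | 2-bromo-6-hydroxy-4-methoxybenzaldehyde | COc1cc(O)c(C=O)c(Br)c1 | intermediate
14 | [(2R,3R)-3-(3,5-dimethoxyphenyl)-7-methoxy-2-(4-methoxyphenyl)-2,3-dihydro-1-benzofuran-5-yl]magnesium bromide | Br[Mg]c1cc(OC)c2c(c1)[C@@H](c1cc(OC)cc(OC)c1)[C@H](c1ccc(OC)cc1)O2 | intermediate (not isolated)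
15 | sodium 3-bromo-2-formyl-5-methoxyphenolate | COc1cc([O-])c(C=O)c(Br)c1.[Na+] | intermediate (not isolated)
16 | 3-bromo-2-{[(2R,3R)-3-(3,5-dimethoxyphenyl)-7-methoxy-2-(4-methoxyphenyl)-2,3-dihydro-1-benzofuran-5-yl](hydroxy)methyl}-5-methoxyphenol (carbinol epimers) | Oc1cc(OC)cc(Br)c1C(O)c1cc(OC)c2c(c1)[C@@H](c1cc(OC)cc(OC)c1)[C@H](c1ccc(OC)cc1)O2 | intermediate
17 | 3-bromo-2-{[(2R,3R)-3-(3,5-dimethoxyphenyl)-7-methoxy-2-(4-methoxyphenyl)-2,3-dihydro-1-benzofuran-5-yl](4-methylbenzenesulfonyl)methyl}-5-methoxyphenol (sulfonyl-carbon epimers) | Oc1cc(OC)cc(Br)c1C(S(=O)(=O)c1ccc(C)cc1)c1cc(OC)c2c(c1)[C@@H](c1cc(OC)cc(OC)c1)[C@H](c1ccc(OC)cc1)O2 | intermediate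
18 | (2R,5R)-hexane-2,5-diol | C[C@@H](O)CC[C@@H](C)O | starting material
19 | (2R,5R)-hexane-2,5-diyl dimethanesulfonate | C[C@@H](OS(C)(=O)=O)CC[C@@H](C)OS(C)(=O)=O | intermediate
20 | (2S,5S)-2,5-dimethylthiolane | C[C@H]1CC[C@H](C)S1 | intermediate
21 | (2S,5S)-1-[(4-methoxyphenyl)methyl]-2,5-dimethylthiolan-1-ium tetrafluoroborate | C[C@H]1CC[C@H](C)[S+]1Cc1ccc(OC)cc1.F[B-](F)(F)F | intermediate
22 | 5-bromo-6-{[(2R,3R)-3-(3,5-dimethoxyphenyl)-7-methoxy-2-(4-methoxyphenyl)-2,3-dihydro-1-benzofuran-5-yl]methylidene}-3-methoxycyclohexa-2,4-dien-1-one | O=C1C=C(OC)C=C(Br)C1=Cc1cc(OC)c2c(c1)[C@@H](c1cc(OC)cc(OC)c1)[C@H](c1ccc(OC)cc1)O2 | intermediate (not isolated)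
23 | [(2S,5S)-2,5-dimethylthiolan-1-ium-1-yl](4-methoxyphenyl)methanide | C[C@H]1CC[C@H](C)[S+]1[CH-]c1ccc(OC)cc1 | intermediate (not isolated)
24 | (2S,3S)-4-bromo-3-[(2R,3R)-3-(3,5-dimethoxyphenyl)-7-methoxy-2-(4-methoxyphenyl)-2,3-dihydro-1-benzofuran-5-yl]-6-methoxy-2-(4-methoxyphenyl)-2,3-dihydro-1-benzofuran | Brc1cc(OC)cc2c1[C@H](c1cc(OC)c3c(c1)[C@@H](c1cc(OC)cc(OC)c1)[C@H](c1ccc(OC)cc1)O3)[C@@H](c1ccc(OC)cc1)O2 | intermediate
25 | 5-[(2R,3R)-5-[(2S,3S)-4-bromo-6-hydroxy-2-(4-hydroxyphenyl)-2,3-dihydro-1-benzofuran-3-yl]-7-hydroxy-2-(4-hydroxyphenyl)-2,3-dihydro-1-benzofuran-3-yl]benzene-1,3-diol | Brc1cc(O)cc2c1[C@H](c1cc(O)c3c(c1)[C@@H](c1cc(O)cc(O)c1)[C@H](c1ccc(O)cc1)O3)[C@@H](c1ccc(O)cc1)O2 | intermediate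
26 | hexaacetate of 25 | Brc1cc(OC(C)=O)cc2c1[C@H](c1cc(OC(C)=O)c3c(c1)[C@@H](c1cc(OC(C)=O)cc(OC(C)=O)c1)[C@H](c1ccc(OC(C)=O)cc1)O3)[C@@H](c1ccc(OC(C)=O)cc1)O2 | intermediate
27 | 4-ethynylphenyl acetate | CC(=O)Oc1ccc(C#C)cc1 | starting material
28 | heptaacetate diarylalkyne | CC(=O)Oc1ccc(C#Cc2cc(OC(C)=O)cc3c2[C@H](c2cc(OC(C)=O)c4c(c2)[C@@H](c2cc(OC(C)=O)cc(OC(C)=O)c2)[C@H](c2ccc(OC(C)=O)cc2)O4)[C@@H](c2ccc(OC(C)=O)cc2)O3)cc1 | intermediate
29 | heptaacetate (Z)-stilbene | CC(=O)Oc1ccc(/C=C\c2cc(OC(C)=O)cc3c2[C@H](c2cc(OC(C)=O)c4c(c2)[C@@H](c2cc(OC(C)=O)cc(OC(C)=O)c2)[C@H](c2ccc(OC(C)=O)cc2)O4)[C@@H](c2ccc(OC(C)=O)cc2)O3)cc1 | intermediate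
30 | 5-[(2R,3R)-7-hydroxy-5-{(2S,3S)-6-hydroxy-2-(4-hydroxyphenyl)-4-[(Z)-2-(4-hydroxyphenyl)ethenyl]-2,3-dihydro-1-benzofuran-3-yl}-2-(4-hydroxyphenyl)-2,3-dihydro-1-benzofuran-3-yl]benzene-1,3-diol | Oc1ccc(/C=C\c2cc(O)cc3c2[C@H](c2cc(O)c4c(c2)[C@@H](c2cc(O)cc(O)c2)[C@H](c2ccc(O)cc2)O4)[C@@H](c2ccc(O)cc2)O3)cc1 | target

## Step count and least certain steps

Total step count: 19. Longest linear sequence: 14 steps (steps 1–6, 9, 10 and 14–19, from aldehyde 1).

**Step 14 (key step).** What may go wrong:
- benzyl transfer from salt 21 to the phenoxide of 17 or to the released sulfinate, competing with ylide formation;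
- loss of the methide by self-condensation or by Friedel–Crafts attack of a dimethoxyphenyl ring;
- weak facial control by the sulfide, or control opposed by the remote unit 2, so that both trans diastereomers form.

Fallback, from 17 back to 24: methide 22 is released from 17 with Cs2CO3 in the presence of 4-methoxybenzaldehyde and the carbene derived from 3-benzyl-5-(2-hydroxyethyl)-4-methylthiazolium chloride. Stetter-type acyl anion addition to the methide carbon should give 2-(2-bromo-6-hydroxy-4-methoxyphenyl)-2-[(2R,3R)-3-(3,5-dimethoxyphenyl)-7-methoxy-2-(4-methoxyphenyl)-2,3-dihydro-1-benzofuran-5-yl]-1-(4-methoxyphenyl)ethan-1-one F1 as an epimer mixture. NaBH4 in MeOH/THF reduces it to 3-bromo-2-{1-[(2R,3R)-3-(3,5-dimethoxyphenyl)-7-methoxy-2-(4-methoxyphenyl)-2,3-dihydro-1-benzofuran-5-yl]-2-hydroxy-2-(4-methoxyphenyl)ethyl}-5-methoxyphenol F2. Catalytic TsOH in CH2Cl2 ionises the 4-methoxybenzylic alcohol and the phenol closes to the trans rings. This path has no control at C3, so 24 is separated by chromatography from its diastereomer (2R,3R)-4-bromo-3-[(2R,3R)-3-(3,5-dimethoxyphenyl)-7-methoxy-2-(4-methoxyphenyl)-2,3-dihydro-1-benzofuran-5-yl]-6-methoxy-2-(4-methoxyphenyl)-2,3-dihydro-1-benzofuran F3.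

**Step 5.** What may go wrong:
- low or reversed enantioinduction with this ortho-alkoxy diaryl carbene;
- azine formation between the carbene and unreacted 9;
- attack of the ether oxygen on the carbene followed by benzyl migration.

Fallback, from 1 back to 11: phenol 1 is treated with an excess of arylmagnesium bromide 5 (the first equivalent is consumed by the phenol) to give 4-bromo-2-[(3,5-dimethoxyphenyl)(hydroxy)methyl]-6-methoxyphenol F4. Exchange with p-toluenesulfinic acid gives 4-bromo-2-[(3,5-dimethoxyphenyl)(4-methylbenzenesulfonyl)methyl]-6-methoxyphenol F5. A [4+1] annulation with the achiral salt 1-[(4-methoxyphenyl)methyl]thiolan-1-ium tetrafluoroborate F6 (from thiolane, 2 and NaBF4) and Cs2CO3 gives the racemic trans ring. Preparative chromatography on a chiral stationary phase then separates 11 from its enantiomer (2S,3S)-5-bromo-3-(3,5-dimethoxyphenyl)-7-methoxy-2-(4-methoxyphenyl)-2,3-dihydro-1-benzofuran F7.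

**Step 15.** What may go wrong:
- Lewis acid ionisation of the two benzylic C2–O1 bonds, followed by bromide capture or intermolecular alkylation of a resorcinol ring instead of reclosure;
- incomplete cleavage of the six ethers.

Fallback, from 24 back to 25: nucleophilic dealkylation with NaSEt in DMF at about 130 °C removes the methyl groups by SN2 attack at carbon. No Lewis acid is present and no benzylic cation can form. The route is rejoined at 25 and no new compound is made.

**Step 18.** What may go wrong:
- over-reduction to the diarylethane;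
- Z-to-E isomerisation on the palladium surface;
- slow uptake by the hindered alkyne next to C3a.

Fallback, from 26 back to 29: Heck reaction of bromide 26 with 4-acetoxystyrene (Pd(OAc)2, P(o-tol)3, Et3N, DMF, 100 °C) gives the heptaacetate (E)-stilbene F8. Triplet-sensitised E-to-Z isomerisation (Ir(ppy)3, blue light, MeCN) should enrich the twisted Z isomer 29, which is separated, and recovered F8 is recycled.

## Further compounds

F1 | step 14 | 2-(2-bromo-6-hydroxy-4-methoxyphenyl)-2-[(2R,3R)-3-(3,5-dimethoxyphenyl)-7-methoxy-2-(4-methoxyphenyl)-2,3-dihydro-1-benzofuran-5-yl]-1-(4-methoxyphenyl)ethan-1-one (epimer mixture) | Oc1cc(OC)cc(Br)c1C(C(=O)c1ccc(OC)cc1)c1cc(OC)c2c(c1)[C@@H](c1cc(OC)cc(OC)c1)[C@H](c1ccc(OC)cc1)O2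
F2 | step 14 | 3-bromo-2-{1-[(2R,3R)-3-(3,5-dimethoxyphenyl)-7-methoxy-2-(4-methoxyphenyl)-2,3-dihydro-1-benzofuran-5-yl]-2-hydroxy-2-(4-methoxyphenyl)ethyl}-5-methoxyphenol (diastereomer mixture) | Oc1cc(OC)cc(Br)c1C(C(O)c1ccc(OC)cc1)c1cc(OC)c2c(c1)[C@@H](c1cc(OC)cc(OC)c1)[C@H](c1ccc(OC)cc1)O2
F3 | step 14 | (2R,3R)-4-bromo-3-[(2R,3R)-3-(3,5-dimethoxyphenyl)-7-methoxy-2-(4-methoxyphenyl)-2,3-dihydro-1-benzofuran-5-yl]-6-methoxy-2-(4-methoxyphenyl)-2,3-dihydro-1-benzofuran | Brc1cc(OC)cc2c1[C@@H](c1cc(OC)c3c(c1)[C@@H](c1cc(OC)cc(OC)c1)[C@H](c1ccc(OC)cc1)O3)[C@H](c1ccc(OC)cc1)O2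
F4 | step 5 | 4-bromo-2-[(3,5-dimethoxyphenyl)(hydroxy)methyl]-6-methoxyphenol (racemic) | COc1cc(Br)cc(C(O)c2cc(OC)cc(OC)c2)c1O
F5 | step 5 | 4-bromo-2-[(3,5-dimethoxyphenyl)(4-methylbenzenesulfonyl)methyl]-6-methoxyphenol (racemic) | COc1cc(Br)cc(C(c2cc(OC)cc(OC)c2)S(=O)(=O)c2ccc(C)cc2)c1O
F6 | step 5 | 1-[(4-methoxyphenyl)methyl]thiolan-1-ium tetrafluoroborate | COc1ccc(C[S+]2CCCC2)cc1.F[B-](F)(F)F
F7 | step 5 | (2S,3S)-5-bromo-3-(3,5-dimethoxyphenyl)-7-methoxy-2-(4-methoxyphenyl)-2,3-dihydro-1-benzofuran | Brc1cc(OC)c2c(c1)[C@H](c1cc(OC)cc(OC)c1)[C@@H](c1ccc(OC)cc1)O2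
F0 | step 15 | none | none
F8 | step 18 | heptaacetate (E)-stilbene (E isomer of 29) | CC(=O)Oc1ccc(/C=C/c2cc(OC(C)=O)cc3c2[C@H](c2cc(OC(C)=O)c4c(c2)[C@@H](c2cc(OC(C)=O)cc(OC(C)=O)c2)[C@H](c2ccc(OC(C)=O)cc2)O4)[C@@H](c2ccc(OC(C)=O)cc2)O3)cc1
A1 | alternative 1 | (2R)-6-chloro-8-methoxy-2-(4-methoxyphenyl)-2,3-dihydro-4H-chromen-4-one | Clc1cc(OC)c2c(c1)C(=O)C[C@H](c1ccc(OC)cc1)O2
A2 | alternative 1 | methyl (2R,3R)-5-chloro-7-methoxy-2-(4-methoxyphenyl)-2,3-dihydro-1-benzofuran-3-carboxylate | Clc1cc(OC)c2c(c1)[C@@H](C(=O)OC)[C@H](c1ccc(OC)cc1)O2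
A3 | alternative 2 | 4-bromo-2-[(1S,2R)-1-(3,5-dimethoxyphenyl)-2-(ethynyloxy)-2-(4-methoxyphenyl)ethyl]furan | Brc1coc(c1)[C@@H](c1cc(OC)cc(OC)c1)[C@H](c1ccc(OC)cc1)OC#C
A4 | alternative 2 | (2R,3R)-5-bromo-3-(3,5-dimethoxyphenyl)-2-(4-methoxyphenyl)-2,3-dihydro-1-benzofuran-7-ol | Brc1cc(O)c2c(c1)[C@@H](c1cc(OC)cc(OC)c1)[C@H](c1ccc(OC)cc1)O2
A5 | alternative 3 | 4-{(2R,3R)-3-[(2R,3R)-3-(3,5-dimethoxyphenyl)-7-methoxy-2-(4-methoxyphenyl)-2,3-dihydro-1-benzofuran-5-yl]oxiran-2-yl}phenyl 4-methylbenzenesulfonate | [C@@H]1(c2cc(OC)c3c(c2)[C@@H](c2cc(OC)cc(OC)c2)[C@H](c2ccc(OC)cc2)O3)[C@@H](c2ccc(OS(=O)(=O)c3ccc(C)cc3)cc2)O1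
A6 | alternative 3 | 3-bromo-5-methoxybenzyne | COC1=CC#CC(Br)=C1
A7 | alternative 3 | 4-{(2S,3S)-4-bromo-3-[(2R,3R)-3-(3,5-dimethoxyphenyl)-7-methoxy-2-(4-methoxyphenyl)-2,3-dihydro-1-benzofuran-5-yl]-6-methoxy-2,3-dihydro-1-benzofuran-2-yl}phenyl 4-methylbenzenesulfonate | Brc1cc(OC)cc2c1[C@H](c1cc(OC)c3c(c1)[C@@H](c1cc(OC)cc(OC)c1)[C@H](c1ccc(OC)cc1)O3)[C@@H](c1ccc(OS(=O)(=O)c3ccc(C)cc3)cc1)O2
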